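**Retrosynthetic overview** (side-chain carbons are C1′–C13′, counted from the lactone)
1. Target 29 ⇐ silyl ether 28 ⇐ enone 27 (C=C hydrogenation and O-debenzylation in one operation) ⇐ β-hydroxy ketone 25 (dehydration).
2. Key disconnection C3′–C4′: lithium-enolate aldol of methyl ketone 23 (carries the C6′ stereocentre) with aldehyde 15 (carries C3).
3. 15 ⇐ butenyl lactone 11 (8-O-demethylation, benzylation, alkene cleavage) ⇐ aryl bromide 8 (Br/Li exchange, CO2, lactonisation) ⇐ (S)-epichlorohydrin opened twice (aryl Grignard, then allyl Grignard).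
4. 23 ⇐ (R)-benzyl glycidyl ether + hexylmagnesium bromide, then protecting-group and oxidation-state changes and methyl addition.
5. Ring order: the benzene ring is bought; the only ring made is the δ-lactone (step 5), before the fragments are joined.

Assumption: Grignard solutions 7 and 17, LDA solution and Dess–Martin periodinane are used as bought, and organometallic steps are quenched with water, so the metal by-product is written as its simplest salt.

**Western fragment (aldehyde 15)**

Step 1
Reactants: 1 1-bromo-3,5-dimethoxybenzene; 2 (S)-epichlorohydrin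
Product: 4 (S)-1-chloro-3-(3,5-dimethoxyphenyl)propan-2-ol, via aryl Grignard reagent 3 (not isolated)
Conditions: Mg, THF, reflux; then CuI (10 mol%), 2 (0.85 equiv), THF, −40 → 0 °C; H2O quench
Reagents that add atoms: magnesium, [Mg] (kept only in intermediate 3)
Why: Copper-catalysed Grignard opening of the epoxide at its unsubstituted carbon (SN2) does not touch the C–O stereocentre, so the future C3 is taken unchanged from the chiral pool.

Step 2
Reactants: 4 (S)-1-chloro-3-(3,5-dimethoxyphenyl)propan-2-ol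
Product: 5 (S)-1-(2-bromo-3,5-dimethoxyphenyl)-3-chloropropan-2-ol
Conditions: NBS (1.05 equiv), MeCN, 0 °C, dark
Reagents that add atoms: N-bromosuccinimide, O=C1CCC(=O)N1Br
Why: Electrophilic aromatic bromination goes to the position para to one methoxy and ortho to the other (next to the side chain), because the site between the two methoxy groups is more hindered; it is done here, before any alkene is present.

Step 3
Reactants: 5 (S)-1-(2-bromo-3,5-dimethoxyphenyl)-3-chloropropan-2-ol
Product: 6 (S)-2-(2-bromo-3,5-dimethoxybenzyl)oxirane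
Conditions: NaOH, MeOH/H2O, 0 °C → rt
Reagents that add atoms: none
Why: Intramolecular Williamson etherification (alkoxide displaces the primary chloride) closes the epoxide without breaking a bond at the stereocentre.

Step 4
Reactants: 6 (S)-2-(2-bromo-3,5-dimethoxybenzyl)oxirane; 7 allylmagnesium bromide
Product: 8 (R)-1-(2-bromo-3,5-dimethoxyphenyl)hex-5-en-2-ol
Conditions: 7 (1.5 equiv), CuI (10 mol%), THF, −40 → −10 °C; H2O quench
Reagents that add atoms: none
Why: Cu-catalysed Grignard epoxide opening at the terminal carbon (SN2) keeps the stereocentre (descriptor changes S→R by CIP only), and the aryl bromide is inert to Grignard/Cu(I) at this temperature.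

Step 5
Reactants: 8 (R)-1-(2-bromo-3,5-dimethoxyphenyl)hex-5-en-2-ol
Product: 11 (R)-3-(but-3-en-1-yl)-6,8-dimethoxyisochroman-1-one, via aryllithium alkoxide 9 (not isolated), via hydroxy acid 10 (not isolated)
Conditions: n-BuLi (2.2 equiv), THF, −78 °C; CO2 (g), −78 °C → rt; 2 M HCl, rt (cat. TsOH, toluene, 50 °C to complete ring closure)
Reagents that add atoms: n-butyllithium, [Li]CCCC (lithium only in intermediate 9); carbon dioxide, O=C=O
Why: Bromine–lithium exchange on the lithium alkoxide, carboxylation of the aryllithium and acid-driven lactonisation of the δ-hydroxy acid form the dihydroisocoumarin with retention at C3.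

Step 6
Reactants: 11 (R)-3-(but-3-en-1-yl)-6,8-dimethoxyisochroman-1-one
Product: 12 (R)-3-(but-3-en-1-yl)-8-hydroxy-6-methoxyisochroman-1-one
Conditions: BCl3 (2 equiv), CH2Cl2, −78 → 0 °C; H2O
Reagents that add atoms: none
Why: Chelation-controlled Lewis-acid demethylation: BCl3 bridges the lactone C=O and the peri 8-methoxy oxygen, so only that methyl ether is cleaved.

Step 7
Reactants: 12 (R)-3-(but-3-en-1-yl)-8-hydroxy-6-methoxyisochroman-1-one
Product: 13 (R)-8-(benzyloxy)-3-(but-3-en-1-yl)-6-methoxyisochroman-1-one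
Conditions: BnBr, K2CO3, DMF, 50 °C
Reagents that add atoms: benzyl bromide, BrCc1ccccc1
Why: Williamson O-benzylation masks the acidic phenol for the enolate step with a group that the later hydrogenation removes at no extra cost.

Step 8
Reactants: 13 (R)-8-(benzyloxy)-3-(but-3-en-1-yl)-6-methoxyisochroman-1-one
Product: 15 3-[(R)-8-(benzyloxy)-6-methoxy-1-oxoisochroman-3-yl]propanal, via vicinal diol 14 (not isolated)
Conditions: OsO4 (2 mol%), NaIO4 (4 equiv), 2,6-lutidine, dioxane/H2O 3:1, rt
Reagents that add atoms: sodium periodate, [Na+].[O-]I(=O)(=O)=O (oxygen passed on by catalytic OsO4); water, O (second hydroxyl of intermediate 14)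
Why: Lemieux–Johnson oxidation (dihydroxylation, then periodate glycol cleavage) converts only the terminal alkene into the aldehyde and leaves the electron-rich arene alone.

**Eastern fragment (ketone 23)**

Step 9
Reactants: 16 (R)-benzyl glycidyl ether; 17 n-hexylmagnesium bromide
Product: 18 (R)-1-(benzyloxy)nonan-2-ol
Conditions: 17 (1.5 equiv), CuI (10 mol%), THF, −30 → 0 °C; H2O quench
Reagents that add atoms: none
Why: Cu-catalysed Grignard opening at the terminal epoxide carbon (SN2) builds the heptyl chain and leaves the pool stereocentre (future C6′) unchanged.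

Step 10
Reactants: 18 (R)-1-(benzyloxy)nonan-2-ol
Product: 19 (R)-[1-(benzyloxy)nonan-2-yloxy](tert-butyl)dimethylsilane
Conditions: TBSCl, imidazole, DMF, rt
Reagents that add atoms: tert-butyldimethylsilyl chloride, CC(C)(C)[Si](C)(C)Cl
Why: Imidazole-promoted silylation protects the secondary alcohol as an ether that survives hydrogenolysis, Grignard addition and LDA.

Step 11
Reactants: 19 (R)-[1-(benzyloxy)nonan-2-yloxy](tert-butyl)dimethylsilane
Product: 20 (R)-2-(tert-butyldimethylsilyloxy)nonan-1-ol
Conditions: H2 (1 atm), 10% Pd/C, EtOAc, rt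
Reagents that add atoms: none
Why: Catalytic hydrogenolysis cleaves the benzyl ether, while the TBS ether is stable under neutral conditions in EtOAc (no silyl migration).

Step 12
Reactants: 20 (R)-2-(tert-butyldimethylsilyloxy)nonan-1-ol
Product: 21 (R)-2-(tert-butyldimethylsilyloxy)nonanal
Conditions: Dess–Martin periodinane, CH2Cl2, 0 °C → rt; used directly
Reagents that add atoms: none
Why: Dess–Martin oxidation is non-basic, so the α-silyloxy aldehyde is formed without epimerisation.

Step 13
Reactants: 21 (R)-2-(tert-butyldimethylsilyloxy)nonanal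
Product: 22 (3R)-3-(tert-butyldimethylsilyloxy)decan-2-ol (C2 epimer mixture)
Conditions: MeMgBr, Et2O, −78 → 0 °C; H2O quench
Reagents that add atoms: methylmagnesium bromide, C[Mg]Br
Why: Grignard addition to the aldehyde; the new carbinol centre is uncontrolled but is erased in the next step.

Step 14
Reactants: 22 (3R)-3-(tert-butyldimethylsilyloxy)decan-2-ol
Product: 23 (R)-3-(tert-butyldimethylsilyloxy)decan-2-one
Conditions: Dess–Martin periodinane, CH2Cl2, rt
Reagents that add atoms: none
Why: Dess–Martin oxidation gives the methyl ketone under neutral conditions that do not enolise the α-silyloxy centre.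

**Fragment union and endgame**

Step 15
Reactants: 23 (R)-3-(tert-butyldimethylsilyloxy)decan-2-one; 15 3-[(R)-8-(benzyloxy)-6-methoxy-1-oxoisochroman-3-yl]propanal
Product: 25 (3R)-8-(benzyloxy)-3-[(6R)-6-(tert-butyldimethylsilyloxy)-3-hydroxy-5-oxotridecyl]-6-methoxyisochroman-1-one (C3′ epimer mixture), via lithium enolate 24 (not isolated)
Conditions: LDA (1.25 equiv), THF, −78 °C, 23 (1.3 equiv), 30 min; 15 (1.0 equiv), −78 °C, 30 min; AcOH quench at −78 °C
Reagents that add atoms: lithium diisopropylamide, CC(C)N([Li])C(C)C (lithium only in intermediate 24)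
Why: Directed aldol addition: LDA deprotonates only the unhindered methyl group (kinetic enolate, C6′ untouched), and the enolate adds to the aldehyde far faster than to the hindered aryl lactone; the C3′ carbinol centre is removed later.

Step 16
Reactants: 25 (3R)-8-(benzyloxy)-3-[(6R)-6-(tert-butyldimethylsilyloxy)-3-hydroxy-5-oxotridecyl]-6-methoxyisochroman-1-one
Product: 27 (3R)-8-(benzyloxy)-3-[(3E,6R)-6-(tert-butyldimethylsilyloxy)-5-oxotridec-3-en-1-yl]-6-methoxyisochroman-1-one, via aldol mesylate 26 (not isolated)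
Conditions: MsCl, Et3N (5 equiv), CH2Cl2, 0 °C → rt
Reagents that add atoms: methanesulfonyl chloride, CS(=O)(=O)Cl (only in intermediate 26)
Why: Mesylation and E1cB elimination give the conjugated (E)-enone; Et3N is too weak to enolise toward the silyloxy-bearing carbon, so C6′ is not epimerised.

Step 17
Reactants: 27 (3R)-8-(benzyloxy)-3-[(3E,6R)-6-(tert-butyldimethylsilyloxy)-5-oxotridec-3-en-1-yl]-6-methoxyisochroman-1-one
Product: 28 (3R)-3-[(6R)-6-(tert-butyldimethylsilyloxy)-5-oxotridecyl]-8-hydroxy-6-methoxyisochroman-1-one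
Conditions: H2 (1 atm), 10% Pd/C, EtOAc, rt
Reagents that add atoms: none
Why: Heterogeneous catalytic hydrogenation saturates the enone C=C and hydrogenolyses the aryl benzyl ether, while the aliphatic ketone, lactone and TBS ether are inert.

Step 18
Reactants: 28 (3R)-3-[(6R)-6-(tert-butyldimethylsilyloxy)-5-oxotridecyl]-8-hydroxy-6-methoxyisochroman-1-one
Product: 29 (3R)-8-hydroxy-3-[(6R)-6-hydroxy-5-oxotridecyl]-6-methoxyisochroman-1-one
Conditions: HF·pyridine, THF/pyridine, 0 °C → rt
Reagents that add atoms: none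
Why: Fluoride-mediated desilylation under mildly acidic conditions frees the α-hydroxy ketone without base-induced ketol isomerisation or epimerisation.

**Compound list**
1 | 1-bromo-3,5-dimethoxybenzene | COc1cc(Br)cc(OC)c1 | starting material
2 | (S)-epichlorohydrin | ClC[C@@H]1CO1 | starting material
3 | 3,5-dimethoxyphenylmagnesium bromide | COc1cc(OC)cc([Mg]Br)c1 | intermediate
4 | (S)-1-chloro-3-(3,5-dimethoxyphenyl)propan-2-ol | COc1cc(OC)cc(C[C@H](O)CCl)c1 | intermediate
5 | (S)-1-(2-bromo-3,5-dimethoxyphenyl)-3-chloropropan-2-ol | COc1cc(OC)c(Br)c(C[C@H](O)CCl)c1 | intermediate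
6 | (S)-2-(2-bromo-3,5-dimethoxybenzyl)oxirane | COc1cc(OC)c(Br)c(C[C@H]2CO2)c1 | intermediate
7 | allylmagnesium bromide | C=CC[Mg]Br | starting material
8 | (R)-1-(2-bromo-3,5-dimethoxyphenyl)hex-5-en-2-ol | COc1cc(OC)c(Br)c(C[C@H](O)CCC=C)c1 | intermediate
9 | lithium (R)-1-(2-lithio-3,5-dimethoxyphenyl)hex-5-en-2-olate | COc1cc(OC)c([Li])c(C[C@H](O[Li])CCC=C)c1 | intermediate
10 | 2-[(R)-2-hydroxyhex-5-en-1-yl]-4,6-dimethoxybenzoic acid | COc1cc(OC)c(C(=O)O)c(C[C@H](O)CCC=C)c1 | intermediate
11 | (R)-3-(but-3-en-1-yl)-6,8-dimethoxyisochroman-1-one | C=CCC[C@@H]1Cc2cc(OC)cc(OC)c2C(=O)O1 | intermediate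
12 | (R)-3-(but-3-en-1-yl)-8-hydroxy-6-methoxyisochroman-1-one | C=CCC[C@@H]1Cc2cc(OC)cc(O)c2C(=O)O1 | intermediate
13 | (R)-8-(benzyloxy)-3-(but-3-en-1-yl)-6-methoxyisochroman-1-one | C=CCC[C@@H]1Cc2cc(OC)cc(OCc3ccccc3)c2C(=O)O1 | intermediate
14 | (3R)-8-(benzyloxy)-3-(3,4-dihydroxybutyl)-6-methoxyisochroman-1-one (diol epimers) | OCC(O)CC[C@@H]1Cc2cc(OC)cc(OCc3ccccc3)c2C(=O)O1 | intermediate
15 | 3-[(R)-8-(benzyloxy)-6-methoxy-1-oxoisochroman-3-yl]propanal | O=CCC[C@@H]1Cc2cc(OC)cc(OCc3ccccc3)c2C(=O)O1 | intermediate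
16 | (R)-benzyl glycidyl ether | C(OCc1ccccc1)[C@H]1CO1 | starting material
17 | n-hexylmagnesium bromide | CCCCCC[Mg]Br | starting material
18 | (R)-1-(benzyloxy)nonan-2-ol | CCCCCCC[C@@H](O)COCc1ccccc1 | intermediate
19 | (R)-[1-(benzyloxy)nonan-2-yloxy](tert-butyl)dimethylsilane | CCCCCCC[C@@H](O[Si](C)(C)C(C)(C)C)COCc1ccccc1 | intermediate
20 | (R)-2-(tert-butyldimethylsilyloxy)nonan-1-ol | CCCCCCC[C@@H](O[Si](C)(C)C(C)(C)C)CO | intermediate
21 | (R)-2-(tert-butyldimethylsilyloxy)nonanal | CCCCCCC[C@@H](O[Si](C)(C)C(C)(C)C)C=O | intermediate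
22 | (3R)-3-(tert-butyldimethylsilyloxy)decan-2-ol (C2 epimers) | CCCCCCC[C@@H](O[Si](C)(C)C(C)(C)C)C(C)O | intermediate
23 | (R)-3-(tert-butyldimethylsilyloxy)decan-2-one | CCCCCCC[C@@H](O[Si](C)(C)C(C)(C)C)C(C)=O | intermediate
24 | lithium (R)-3-(tert-butyldimethylsilyloxy)dec-1-en-2-olate | CCCCCCC[C@@H](O[Si](C)(C)C(C)(C)C)C(=C)O[Li] | intermediate
25 | (3R)-8-(benzyloxy)-3-[(6R)-6-(tert-butyldimethylsilyloxy)-3-hydroxy-5-oxotridecyl]-6-methoxyisochroman-1-one (C3′ epimers) | CCCCCCC[C@@H](O[Si](C)(C)C(C)(C)C)C(=O)CC(O)CC[C@@H]1Cc2cc(OC)cc(OCc3ccccc3)c2C(=O)O1 | intermediate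
26 | 3′-O-methanesulfonate of 25 | CCCCCCC[C@@H](O[Si](C)(C)C(C)(C)C)C(=O)CC(OS(C)(=O)=O)CC[C@@H]1Cc2cc(OC)cc(OCc3ccccc3)c2C(=O)O1 | intermediate
27 | (3R)-8-(benzyloxy)-3-[(3E,6R)-6-(tert-butyldimethylsilyloxy)-5-oxotridec-3-en-1-yl]-6-methoxyisochroman-1-one | CCCCCCC[C@@H](O[Si](C)(C)C(C)(C)C)C(=O)/C=C/CC[C@@H]1Cc2cc(OC)cc(OCc3ccccc3)c2C(=O)O1 | intermediate
28 | (3R)-3-[(6R)-6-(tert-butyldimethylsilyloxy)-5-oxotridecyl]-8-hydroxy-6-methoxyisochroman-1-one | CCCCCCC[C@@H](O[Si](C)(C)C(C)(C)C)C(=O)CCCC[C@@H]1Cc2cc(OC)cc(O)c2C(=O)O1 | intermediate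
29 | (3R)-8-hydroxy-3-[(6R)-6-hydroxy-5-oxotridecyl]-6-methoxyisochroman-1-one | CCCCCCC[C@@H](O)C(=O)CCCC[C@@H]1Cc2cc(OC)cc(O)c2C(=O)O1 | target

**Totals**
Total step count: 18. Longest linear sequence: 12 steps (steps 1–8, then 15–18); the eastern fragment takes 6 steps (9–14).

**Three steps most likely to fail, with fallbacks**

Step 5 (dianion formation, CO2 capture, lactonisation). Adventitious protonation of the aryllithium or butylation by the butyl bromide formed would give debrominated or butylated material. The fallback sets out from 8 and avoids organolithium chemistry: palladium-catalysed carbonylative lactonisation (Pd(OAc)2, Xantphos, CO 1–5 bar, Et3N, toluene, 90 °C). Oxidative addition into C–Br, CO insertion and capture of the acyl-palladium by the side-chain hydroxyl give the lactone directly, and the route is rejoined at 11. No new compound is made on the way (none F0).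

Step 15 (lithium-enolate aldol). The basic enolate may enolise the aldehyde, or the aldolate may revert. The fallback sets out from 23, which is converted (LDA, TMSCl, THF, −78 °C) into the isolated kinetic silyl enol ether (R)-3-(tert-butyldimethylsilyloxy)-2-(trimethylsilyloxy)dec-1-ene F1. A Mukaiyama aldol of this with 15 (BF3·OEt2, CH2Cl2, −78 °C, aqueous work-up) is non-basic, proceeds through an open transition state, and comes back to the route at 25.

Step 16 (mesylation and elimination). Retro-aldol cleavage, or epimerisation at C6′ if a stronger base is needed, could erode the material. The fallback sets out from 25 and removes the C3′ hydroxyl by radical deoxygenation instead of elimination. Phenyl chlorothionoformate, pyridine and DMAP in CH2Cl2 give the 3′-O-(phenoxythiocarbonyl) derivative of 25 F2. Bu3SnH and AIBN in toluene at 80 °C (Barton–McCombie) give (3R)-8-(benzyloxy)-3-[(6R)-6-(tert-butyldimethylsilyloxy)-5-oxotridecyl]-6-methoxyisochroman-1-one F3. Hydrogenolysis of its benzyl ether (H2, Pd/C, EtOAc) comes back to the route at 28.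

**Further compounds**
F0 | step 5 | none | none
F1 | step 15 | (R)-3-(tert-butyldimethylsilyloxy)-2-(trimethylsilyloxy)dec-1-ene | CCCCCCC[C@@H](O[Si](C)(C)C(C)(C)C)C(=C)O[Si](C)(C)C
F2 | step 16 | 3′-O-(phenoxythiocarbonyl) derivative of 25 | CCCCCCC[C@@H](O[Si](C)(C)C(C)(C)C)C(=O)CC(OC(=S)Oc1ccccc1)CC[C@@H]1Cc2cc(OC)cc(OCc3ccccc3)c2C(=O)O1
F3 | step 16 | (3R)-8-(benzyloxy)-3-[(6R)-6-(tert-butyldimethylsilyloxy)-5-oxotridecyl]-6-methoxyisochroman-1-one | CCCCCCC[C@@H](O[Si](C)(C)C(C)(C)C)C(=O)CCCC[C@@H]1Cc2cc(OC)cc(OCc3ccccc3)c2C(=O)O1
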